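**Retrosynthetic overview**

1. Rings A (fused arene) and C (pendant aryl) are bought. Phenol 1, as benzyl ether 2, brings ring A with C4, C3 and the CH2 on C3; aldehyde 3, as vinyl carbinol 4, brings ring C with C1, C2 and the CH2 on C2 (tetralin numbering, C1 = ArCH).
2. Disconnection C1–C8a: a catalytic enantioselective allylic Friedel–Crafts alkylation of 2 by 4 gives the 1,7-diene 5 and sets C1.
3. Disconnection C2–C3 together with both C–O bonds: zirconocene bicyclisation of 5 closes ring B and a zirconacyclopentane in one event (trans-fused zirconabicycle 6); O2 in the same flask turns the two C–Zr bonds into the CH2OH groups of diol 7.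
4. Double O-debenzylation of 7 gives the target 8, which is (1R,2S,3S).
5. Ring order: A and C pre-formed; ring B and the transient metallacycle form together in the key step; no other ring is made.

Assumption: the (R)-configured ligand of step 3 is taken to give (R)-5; if the sense of induction is the opposite, the (S)-ligand is used and nothing else changes.

**Step 1**
Reactants: 1 4-allyl-2,6-dimethoxyphenol (methoxyeugenol)
Product: 2 5-allyl-2-(benzyloxy)-1,3-dimethoxybenzene
Conditions: BnBr (1.1 equiv), K2CO3 (1.5 equiv), DMF, 25 °C, 6 h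
Reagents that add atoms: benzyl bromide, BrCc1ccccc1
Why: Williamson ether synthesis on the only acidic site; the benzyl ether masks the phenol for the acid-promoted and organometallic steps that follow.

**Step 2**
Reactants: 3 4-(benzyloxy)-3-methoxybenzaldehyde (O-benzylvanillin)
Product: 4 rac-1-[4-(benzyloxy)-3-methoxyphenyl]prop-2-en-1-ol
Conditions: CH2=CHMgBr (1.2 equiv), THF, −78 → 0 °C; sat. aq. NH4Cl; used crude (no acidic silica)
Reagents that add atoms: vinylmagnesium bromide, C=C[Mg]Br
Why: Grignard 1,2-addition to the aldehyde; the carbinol may be racemic because its stereocentre is erased in the π-allyl intermediate of step 3.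

**Step 3**
Reactants: 2 5-allyl-2-(benzyloxy)-1,3-dimethoxybenzene (3 equiv, excess recovered) and 4 rac-1-[4-(benzyloxy)-3-methoxyphenyl]prop-2-en-1-ol
Product: 5 1-allyl-4-(benzyloxy)-2-[(1R)-1-[4-(benzyloxy)-3-methoxyphenyl]prop-2-en-1-yl]-3,5-dimethoxybenzene
Conditions: [Ir(cod)Cl]2 (4 mol %), (R)-5-(dinaphtho[2,1-d:1′,2′-f][1,3,2]dioxaphosphepin-4-yl)-5H-dibenzo[b,f]azepine (phosphoramidite–olefin ligand, 16 mol %), Zn(OSO2CF3)2 (20 mol %), ClCH2CH2Cl, 25 °C, 24 h
Reagents that add atoms: none
Why: Proposed new method: acid-assisted ionisation of racemic 4 on the monovalent iridium–phosphoramidite–olefin complex gives a trivalent-iridium π-allyl that is attacked at its aryl-bearing terminus, on the face left open by the ligand, by the only free ring carbon of 2 (ortho and para to methoxy groups), so both enantiomers of 4 converge on (R)-5 and C1 is set by the catalyst; the closest known reactions are the iridium-catalysed enantioselective Friedel–Crafts-type allylic alkylations of indoles and phenols and the alkene- and arene-terminated allylic couplings of this same catalyst system.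

**Step 4**
Reactants: 5 1-allyl-4-(benzyloxy)-2-[(1R)-1-[4-(benzyloxy)-3-methoxyphenyl]prop-2-en-1-yl]-3,5-dimethoxybenzene
Product: 7 [(1R,2S,3S)-7-(benzyloxy)-1-[4-(benzyloxy)-3-methoxyphenyl]-3-(hydroxymethyl)-6,8-dimethoxy-1,2,3,4-tetrahydronaphthalen-2-yl]methanol, via trans-fused zirconabicycle 6 (not isolated)
Conditions: (C5H5)2ZrCl2 (1.3 equiv), n-C4H9Li (2.6 equiv), THF, −78 °C, 1 h; add 5, −78 → 25 °C, 3 h, then 55 °C, 2 h; O2 (1 atm), −78 → 25 °C; 1 M HCl; chromatography, then recrystallisation of 7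
Reagents that add atoms: dioxygen, O=O; zirconocene dichloride, Cl[Zr](Cl)(C1C=CC=C1)C1C=CC=C1 (its (C5H5)2Zr unit is held only in intermediate 6)
Why: Negishi-type zirconocene diene bicyclisation (reductive coupling of the two vinyl groups on divalent zirconium) forms the C2–C3 bond, ring B and the zirconacyclopentane together, the reversible cyclisation settling on warming in the trans-fused zirconabicycle whose C1 aryl group is trans to the C2 CH2–Zr arm (C2 and C3 set relative to C1), after which O2 inserts into both C–Zr bonds without touching a stereocentre.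

**Step 5**
Reactants: 7 [(1R,2S,3S)-7-(benzyloxy)-1-[4-(benzyloxy)-3-methoxyphenyl]-3-(hydroxymethyl)-6,8-dimethoxy-1,2,3,4-tetrahydronaphthalen-2-yl]methanol
Product: 8 [(1R,2S,3S)-7-hydroxy-1-(4-hydroxy-3-methoxyphenyl)-3-(hydroxymethyl)-6,8-dimethoxy-1,2,3,4-tetrahydronaphthalen-2-yl]methanol (target)
Conditions: H2 (1 atm), palladium on carbon (Pd/C, 10 wt %), EtOAc–MeOH 1:1, 25 °C, 4 h
Reagents that add atoms: none
Why: Catalytic hydrogenolysis of the two aryl benzyl ethers; the molecule has no alkene or other reducible group left and no stereocentre is affected.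

**Compound list**

1 | 4-allyl-2,6-dimethoxyphenol | C=CCc1cc(OC)c(O)c(OC)c1 | starting material
2 | 5-allyl-2-(benzyloxy)-1,3-dimethoxybenzene | C=CCc1cc(OC)c(OCc2ccccc2)c(OC)c1 | intermediate
3 | 4-(benzyloxy)-3-methoxybenzaldehyde | COc1cc(C=O)ccc1OCc1ccccc1 | starting material
4 | rac-1-[4-(benzyloxy)-3-methoxyphenyl]prop-2-en-1-ol (racemic) | COc1cc(C(O)C=C)ccc1OCc1ccccc1 | intermediate
5 | 1-allyl-4-(benzyloxy)-2-[(1R)-1-[4-(benzyloxy)-3-methoxyphenyl]prop-2-en-1-yl]-3,5-dimethoxybenzene | COc1cc([C@@H](C=C)c2c(CC=C)cc(OC)c(OCc3ccccc3)c2OC)ccc1OCc1ccccc1 | intermediate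
6 | trans-fused zirconabicycle: bis(cyclopentadienyl)zirconacyclopentane fused at C2–C3 of the (1R,2S,3S)-7-(benzyloxy)-1-[4-(benzyloxy)-3-methoxyphenyl]-6,8-dimethoxytetralin, Zr bound to the CH2 on C2 and the CH2 on C3, aryl on C1 trans to the C2 arm (not isolated) | COc1cc([C@@H]2c3c(cc(OC)c(OCc4ccccc4)c3OC)C[C@@H]3C[Zr](C4C=CC=C4)(C4C=CC=C4)C[C@@H]23)ccc1OCc1ccccc1 | intermediate
7 | [(1R,2S,3S)-7-(benzyloxy)-1-[4-(benzyloxy)-3-methoxyphenyl]-3-(hydroxymethyl)-6,8-dimethoxy-1,2,3,4-tetrahydronaphthalen-2-yl]methanol | COc1cc([C@@H]2c3c(cc(OC)c(OCc4ccccc4)c3OC)C[C@H](CO)[C@H]2CO)ccc1OCc1ccccc1 | intermediate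
8 | [(1R,2S,3S)-7-hydroxy-1-(4-hydroxy-3-methoxyphenyl)-3-(hydroxymethyl)-6,8-dimethoxy-1,2,3,4-tetrahydronaphthalen-2-yl]methanol | COc1cc([C@@H]2c3c(cc(OC)c(O)c3OC)C[C@H](CO)[C@H]2CO)ccc1O | target

**Totals and risks**

Total step count: 5. Longest linear sequence: 4 steps (1 → 2 → 5 → 7 → 8, or equally 3 → 4 → 5 → 7 → 8).

The three steps most likely to fail are steps 4, 3 and 5, in that order of risk; they are discussed below in route order.

Step 3 may fail in three ways: the hindered ring carbon of 2 may attack the linear allyl terminus, an uncatalysed ionisation of the electron-rich carbinol may erode the enantiomeric excess, or 4 may alkylate its own ring C. The fallback replaces the C–H alkylation by an organometallic allylic arylation; it sets out from 2 and 4 and comes back at 5. Ether 2 is brominated at its free ring position (NBS, MeCN, 0 °C) to 1-allyl-4-(benzyloxy)-2-bromo-3,5-dimethoxybenzene F1. Mg turnings and LiCl in THF convert it into the Grignard reagent [6-allyl-3-(benzyloxy)-2,4-dimethoxyphenyl]magnesium bromide F2. Carbinol 4 with SOCl2 and pyridine in Et2O gives, with allylic transposition, (E)-1-(benzyloxy)-4-(3-chloroprop-1-en-1-yl)-2-methoxybenzene F3. F2 and F3 are joined with CuBr·SMe2 (3 mol %) and a chiral BINOL-derived phosphoramidite in CH2Cl2 at −78 °C (SN2′-selective copper-catalysed asymmetric allylic arylation), the ligand antipode chosen to give (R)-5.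

Step 4 is the most exposed step of the route, for three reasons:
- Low-valent zirconium may move the double bond of the doubly benzylic allyl unit of 5 into conjugation before it cyclises.
- The C1/C2 relationship rests on a balance between the peri contact of the C1 aryl group with the 8-methoxy group and its contact with a cyclopentadienyl ring, so the 1,2-cis isomer may compete.
- Oxidation of C–Zr bonds with O2 is often only moderate in yield.

The fallback avoids the metallacycle and closes ring B by an intramolecular oxidative enolate coupling; it sets out from 5 and comes back at 7.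
- Both vinyl groups of 5 are hydroborated with 9-borabicyclo[3.3.1]nonane and oxidised (NaOH, H2O2) to (R)-3-[3-(benzyloxy)-6-(3-hydroxypropyl)-2,4-dimethoxyphenyl]-3-[4-(benzyloxy)-3-methoxyphenyl]propan-1-ol F4.
- Oxidation (TEMPO cat., NaOCl, NaClO2) gives (R)-3-[3-(benzyloxy)-6-(2-carboxyethyl)-2,4-dimethoxyphenyl]-3-[4-(benzyloxy)-3-methoxyphenyl]propanoic acid F5.
- Esterification (MeOH, H2SO4 cat.) gives its dimethyl ester, methyl (R)-3-[3-(benzyloxy)-2,4-dimethoxy-6-(3-methoxy-3-oxopropyl)phenyl]-3-[4-(benzyloxy)-3-methoxyphenyl]propanoate F6.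
- The bis-enolate (LiN(CH(CH3)2)2, 2.2 equiv, THF, −78 °C) is coupled with I2 to form the C2–C3 bond. The crude product is equilibrated with NaOMe in MeOH; C2 and C3 are epimerisable, C1 is not and anchors the absolute configuration. The expected thermodynamic product is the all-trans diester dimethyl (1R,2S,3S)-7-(benzyloxy)-1-[4-(benzyloxy)-3-methoxyphenyl]-6,8-dimethoxy-1,2,3,4-tetrahydronaphthalene-2,3-dicarboxylate F7.
- LiAlH4 in THF at 0 °C reduces F7 to 7.

Step 5 can stall on the electron-rich, strongly adsorbing polyphenol, and the very polar product is hard to purify. The fallback changes both the cleavage chemistry and the isolation; it sets out from 7 and comes back at 8. The benzyl ethers are cleaved with BCl3 and pentamethylbenzene as cation scavenger (CH2Cl2, −78 °C). The crude tetrol is acetylated (Ac2O, pyridine) to [(1R,2S,3S)-7-acetoxy-1-(4-acetoxy-3-methoxyphenyl)-6,8-dimethoxy-1,2,3,4-tetrahydronaphthalene-2,3-diyl]bis(methylene) diacetate F8, which is purified by chromatography or crystallisation. Transesterification with catalytic NaOMe in MeOH then gives 8.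

**Further compounds**

F1 | step 3 | 1-allyl-4-(benzyloxy)-2-bromo-3,5-dimethoxybenzene | C=CCc1cc(OC)c(OCc2ccccc2)c(OC)c1Br
F2 | step 3 | [6-allyl-3-(benzyloxy)-2,4-dimethoxyphenyl]magnesium bromide | C=CCc1cc(OC)c(OCc2ccccc2)c(OC)c1[Mg]Br
F3 | step 3 | (E)-1-(benzyloxy)-4-(3-chloroprop-1-en-1-yl)-2-methoxybenzene | COc1cc(/C=C/CCl)ccc1OCc1ccccc1
F4 | step 4 | (R)-3-[3-(benzyloxy)-6-(3-hydroxypropyl)-2,4-dimethoxyphenyl]-3-[4-(benzyloxy)-3-methoxyphenyl]propan-1-ol | COc1cc([C@@H](CCO)c2c(CCCO)cc(OC)c(OCc3ccccc3)c2OC)ccc1OCc1ccccc1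
F5 | step 4 | (R)-3-[3-(benzyloxy)-6-(2-carboxyethyl)-2,4-dimethoxyphenyl]-3-[4-(benzyloxy)-3-methoxyphenyl]propanoic acid | COc1cc([C@@H](CC(=O)O)c2c(CCC(=O)O)cc(OC)c(OCc3ccccc3)c2OC)ccc1OCc1ccccc1
F6 | step 4 | methyl (R)-3-[3-(benzyloxy)-2,4-dimethoxy-6-(3-methoxy-3-oxopropyl)phenyl]-3-[4-(benzyloxy)-3-methoxyphenyl]propanoate | COc1cc([C@@H](CC(=O)OC)c2c(CCC(=O)OC)cc(OC)c(OCc3ccccc3)c2OC)ccc1OCc1ccccc1
F7 | step 4 | dimethyl (1R,2S,3S)-7-(benzyloxy)-1-[4-(benzyloxy)-3-methoxyphenyl]-6,8-dimethoxy-1,2,3,4-tetrahydronaphthalene-2,3-dicarboxylate | COc1cc([C@@H]2c3c(cc(OC)c(OCc4ccccc4)c3OC)C[C@H](C(=O)OC)[C@H]2C(=O)OC)ccc1OCc1ccccc1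
F8 | step 5 | [(1R,2S,3S)-7-acetoxy-1-(4-acetoxy-3-methoxyphenyl)-6,8-dimethoxy-1,2,3,4-tetrahydronaphthalene-2,3-diyl]bis(methylene) diacetate | COc1cc([C@@H]2c3c(cc(OC)c(OC(C)=O)c3OC)C[C@H](COC(C)=O)[C@H]2COC(C)=O)ccc1OC(C)=O
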